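**Slowness first.** I call slowness the time of a reading divided by minus the natural log of the share not yet turned to product; it is the inverse of an apparent first-order constant. At 10.0 min, the south-west run gives 17.2 min at c(starting material) = 7.3 × 10⁻⁴ M, and the north-west run gives 71.8 min at 0.0091 M, so slowness rises with the charge. I draw a straight line through both and call 1.92 mM the doubling charge: the charge at which the line has climbed by its own value at no charge, which is 12.5 min.

| flask | starting material | reagent | protic impurity | remark | time |
|---|---|---|---|---|---|
| south-west | 7.3 × 10⁻⁴ M | 5 mM | 0.040 mM | run made earlier |  |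
| north-west | 0.0091 M | 5 mM | 0.040 mM | run made earlier |  |
| blue | 0.0010 M | 5.00 mM | 0.0400 mM |  | 10 min |
| grey | 0.0030 M | 5.00 mM | 0.0400 mM |  | 10 min |
| amber | 0.0020 M | 5.00 mM | 0.0400 mM |  | 10 min |
| teal | 0.0012 M | 5.00 mM | 0.0400 mM |  | 10 min |
| red | 6.0 × 10⁻⁴ M | 5.00 mM | 0.0400 mM |  | 10 min |
| violet | 0.0060 M | 5.00 mM | 0.0400 mM |  | 10 min |

| south-west: time / min | south-west: product / % | north-west: time / min | north-west: product / % |
|---|---|---|---|
| 1.50 | 16 | 1.50 | 7 |
| 3.00 | 23 | 3.00 | 9 |
| 5.00 | 29 | 5.00 | 9 |
| 6.00 | 35 | 6.00 | 11 |
| 8.00 | 41 | 8.00 | 17 |
| 10.0 | 44 | 10.0 | 13 |

(readings scatter by 2 percentage points)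



1. the flasks put in order of amount of product, in percent of the starting material charged, best first, at 10 min (blue / grey / amber / teal / red / violet)
2. the amount of product, in percent of the starting material charged of the flask you put first, at 10 min
3. the amount of product, in percent of the starting material charged of the flask you put last, at 10 min

**What matters.** The reagent can stay out of the line, since c(reagent) is 5 mM in the runs and 5.00 mM in the new flasks. The protic impurity is 6.67% of red's charge and 5.48% of the south-west charge, a gap of 1.2 percentage points, so I add no term for it.

The north-west end reading is the weak number: 13% stands below the 17% read at 8.00 min, with a scatter of 2 points. Using that earlier reading gives a slowness of 42.9 min and a doubling charge of 4.89 mM, with the line starting at 15.0 min. Violet then moves from 17.6% to 25.9%, while red moves from 45.7% to 44.8%. The slope stays upward, so my order by rising charge stands, and I commit to the first pair, read at the asked time.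

**The forecast.** It gives red > blue > teal > amber > grey > violet, with 46% and 18%, and says “red's lead is the least certain point”. I place the weak point at violet.

    reagent + intermediate → product (k = 454 /M/s)
    starting material + protic impurity → quenched substrate (k = 129 /M/s)
    starting material ⇌ intermediate + leaving ligand (K = 1.03 × 10⁻⁷ M, k = 0.00530 /s)

**The flask.** Red gives 46.3% and violet 18.0%, in the order red > blue > teal > amber > grey > violet. At 10.0 min, violet holds 0.00108 M of leaving ligand against 2.78 × 10⁻⁴ M in red. Violet's yield means a slowness of 50.4 min, and the line with its doubling charge of 1.92 mM gives 51.6 min. For a neighbour of violet charged with 0.0036 M, the line gives 24.3%, and that flask holds 22.9% of product.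

Readings and results are calculated for substances that don't exist; the scatter is artificial.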